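The constants used here are those of an exercise; the rest is arithmetic.

Every substrate takes up one coupling partner to become mono adduct and a second to become double product, so I count partner first.

    substrate + coupling partner → mono adduct + released group (k1 = 1.0 M⁻¹ s⁻¹)
    crystals ⇌ released group, rate k2*(cs2 - [released group]) while solid is left; crystals form when [released group] > cs2 (cs2 = 0.075 M, k2 = 15 s⁻¹)
    coupling partner + mono adduct → double product + released group (k3 = 0.96 M⁻¹ s⁻¹)

substrate 0.091 M; coupling partner 0.164 M (fed, over 2.5 s); time 10 min

- why nothing more happens at 10 min, or that something still does (all of the substrate has reacted / it is still moving / forward and back rates have come level / the coupling partner has run out first)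
- how much of the substrate has reacted by 10 min
- how much double product there is at 10 min, in percent of the substrate charged
- how much mono adduct there is at 10 min, in percent of the substrate charged

- what is said of released group includes crystals
- crystals is a solid; its amount is given per volume of the solution
- the reaction counts as stopped when no species that holds the substrate changes by six tenths of a point or more over the second half of the time
- run time (flask): 10 min

I write s, m and d for substrate, mono adduct and double product as fractions of the substrate charge, so s + m + d = 1.

1. I turn the question round: what must be true for the whole substrate charge to reach double product? This flask would need two partner per substrate, 0.182 M, but it holds 0.164 M.

2. So I carry one quantity, the partner gap 0.198: the equivalents of partner missing from two per substrate.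

3. Partner consumed, in equivalents, is 1 − s + d, which equals 2 − 2s − m. Once the charge is consumed, 2s + m therefore equals the gap.

4. Each by its own step alone, with the other concentrations as if their whole charge were there at once, the half-lives are 0.070 min for substrate and 0.073 min for mono adduct, both shorter than 10 min . The partner charge is less than two per substrate, so I expect partner to be the limiting reagent in this flask, and d to stay below 90.1%. My rule gives the weighted sum 2s + m, not the split between s and m.

5. The forecast says the coupling partner has run out first, with conversion 96.4%, double product 83.8% and mono adduct 12.7%, on the ground that “full double coupling needs 2”.

At 10 min the result for this flask is that the coupling partner has run out first, with 0% of the partner charge left, conversion 96.4%, double product 83.8% and mono adduct 12.7%, the forecast's figures. Here 2s + m comes to 0.199 against the gap of 0.198. In the neighbour flask with 0.23 M of substrate, the gap is 1.29. At 10.0 min that neighbour holds 0 partner by its own line 0%, substrate 46.2% and mono adduct 36.2%, so its 2s + m comes to 1.29.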